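## Structural features

The target is a flavonol. A benzene ring A is fused to a 4-pyranone ring C (together a 4H-chromen-4-one); ring C carries a 3,4-dimethoxyphenyl ring B at C2 through the C2–C1' bond and a free hydroxyl at C3, and ring A carries one substituent, a prenyl (3-methylbut-2-enyl) ether at O7. There is no stereocentre, so no stereochemical relationship has to be set or preserved. The fragile parts are the prenyl ether and the 3-hydroxy-4-pyranone: the prenyl alkene is lost under hydrogenation, halogenation or peracid conditions, its allyl aryl ether linkage is cleaved by acid or rearranges on strong heating, and the pyranone enol chelates and is sensitive to oxidants. The two methyl ethers on ring B are robust, so O7 must carry its own distinguishable protecting group from the start. The difficulty is regiochemistry and ordering: ring A is oxygenated at C7 only, the C3 oxygen sits on a carbon that a propiolic acid annulation cannot oxygenate, and the prenyl group must come after every reductive step. The key step exploits the fact that ring A is joined to ring C through two neighbouring carbons, C8a (bearing O1) and C4a (bearing the C4 carbonyl). An aryne whose formal triple bond lies between these carbons can take up the O–C(=O) unit of a carboxylic acid across it, and an arylpropiolic acid delivers C3, C2 and ring B in the same operation.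

## Logic of the disconnections

18 to 15: the C3–O bond is cut first. The C3 hydroxyl is the one substituent the annulation cannot bring, and removing it leaves a plain flavone with no chelating enol. The forward step must functionalise the single vinylic C3–H (through 16 and 17) with an oxidant that spares the prenyl alkene.

15 to 14: the O7–CH2 bond of the prenyl ether is cut. This keeps the alkene out of all earlier chemistry, in particular the reductive step. The forward alkylation is unambiguous because 14 has one free hydroxyl and no C3–OH yet.

14 to 13: a C5–Cl bond and an O7–benzyl bond are added retrosynthetically. The chlorine serves only to steer the aryne, and benzyl is chosen because one hydrogenolysis removes both. The forward step must cleave C–Cl and O–CH2Ph without reducing C2=C3.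

13 to 7 and 10: O1–C8a, C4–C4a and O1–C2 are cut, which opens ring C and splits the molecule into two benzenoid halves of similar size. Forward, 7 gives aryne 11, 10 inserts to give 12, and 12 closes. The demands are oxygen attack at C8a rather than C4a (met by the C5 chlorine), acyl transfer faster than protonation, and 6-endo rather than 5-exo closure.

7 to 3: the C–Si and O–S bonds are cut. Silicon is delivered from oxygen to carbon within the molecule (through 4, 5 and 6), so the silicon position is fixed by the bromine position in 3. The forward step needs bromine–lithium exchange that leaves chlorine untouched.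

3 to 2 to 1: the C–Br bond, then the C–Cl bond, are cut. Both halogens sit ortho to the free hydroxyl, the strongest director, whose para position is blocked; this leads back to a symmetrical commercial phenol. The forward demand is clean mono-chlorination before bromination.

10 to 8: the bond between the alkyne carbon and the carboxyl carbon is cut. Carboxylation of acetylide 9 makes it in one step from a commercial terminal alkyne.

## Other disconnections considered

Alternative 1: Ring B is cut at C1'–C2' and C5'–C6', leading to the 2-ethynylchromone A2 (ring A, ring C, the prenyl ether and an acetylated C3 oxygen in place) and the symmetrical diene A3. Forward, a thermal [4+2] cycloaddition would give the cyclohexa-1,4-diene A1, which would be dehydrogenated to the arene and deacetylated to reach 18.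
- In its favour: the diene is symmetrical, so there is no regiochemical question. On this point it is better than the chosen plan, which needs a sacrificial chlorine. The C3 oxygen and the prenyl ether are present from the start, so no late C–H oxidation is needed, which is also better.
- Against it: the ring being built is a veratryl unit that can be bought. A2 is itself a multi-step target. Its alkyne is only moderately activated, and the heat required could trigger Claisen rearrangement of the aryl prenyl ether. A1 is a bis-enol ether prone to hydrolysis, and its aromatisation needs an oxidant that spares the prenyl alkene.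
- Comparison: structurally, the chosen plan spends its key step on the heterocycle, where the complexity lies (three bonds), while this one forms two C–C bonds in the simplest ring. Mechanistically, both key steps are well-understood additions to a strained or activated triple bond. In step count this plan is expected to be longer once A2 is included.

Alternative 2: Ring C is cut at O1–C2 and at the C3–O bond, leading to the aurone dibromide A5 and, before it, the aurone A6 (aldol condensation of a coumaranone with the aryl aldehyde). Forward, bromine would add across the exocyclic alkene of A6. Ethanolic alkali would then open the five-membered ring of A5 to an α-diketone with a benzylic bromide, the phenoxide would displace that bromide to close the six-membered ring, and enolisation would give A4. Prenylation at O7 would then give 18.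
- In its favour: it is about four steps from a commercial coumaranone, so on step economy it is better than the eight-step chosen plan. The C3 hydroxyl is created by the rearrangement itself, which is better than late lithiation. Ring A oxygenation comes fixed in the coumaranone, which is better than relying on a directing group.
- Against it: bromine addition must compete with nuclear bromination of two electron-rich rings (a free phenol and the veratryl ring). The electron-rich benzylic bromide of A5 can ionise, so elimination or solvolysis may compete with ring expansion. The prenyl group cannot survive bromination, so the end depends on alkylating O7 of A4 selectively beside the 3-OH.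
- Comparison: both key steps are cascades ending in a phenoxide ring closure, by SN2 at a benzylic carbon here and by conjugate addition in the chosen plan. The chosen plan is longer, but each of its selectivity problems is met by a designed element (the chlorine director, and a single free hydroxyl at the alkylation stage). This alternative is the more economical if the bromination and the selective alkylation behave.

Alternative 3: The C3–C4 bond is cut, leading to the dialdehyde A8. Forward, a triazolium-derived N-heterocyclic carbene would turn the aromatic aldehyde into an acyl anion equivalent that adds to the aliphatic aldehyde, giving the trans dihydroflavonol A7 as a racemate. Dehydrogenation across C2–C3 would give 18.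
- In its favour: the prenyl ether is present from the start and should tolerate the mild organocatalytic conditions. The C3 oxygen arrives as the carbinol formed in the key step, which is better than late lithiation. Ring A regiochemistry is fixed by a prenylated salicylaldehyde, also better. The step count could equal or beat the chosen plan.
- Against it: A8 is an α-aryl-α-aryloxy acetaldehyde that enolises easily, is prone to self-aldol reaction and air oxidation, and is awkward to prepare. The two aldehydes must be told apart by the catalyst, or homo-benzoin and the reversed cross-product will compete. Two stereocentres are made only to be destroyed. The final dehydrogenation needs an oxidant that spares the prenyl alkene.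
- Comparison: mechanistically the umpolung closure is milder than an aryne at high temperature, which is a point in its favour. Structurally it forms one ring bond where the chosen key step forms three. Its risk sits in one unstable intermediate, whereas the chosen plan uses stable, storable precursors.

Key step: step 5

Remark on the chemistry: the regiochemistry of 7, 11 and 13 was traced atom by atom (the silicon-bearing carbon becomes C8a, the triflate-bearing carbon C4a, chlorine C5, benzyloxy C7) and is self-consistent, so no structure needed correcting. Chlorine is kept as director because it survives the bromine–lithium exchange and distorts the aryne strongly. Silylation, silyl migration and triflation are merged into one pot to keep the count low. Compounds 1 and 8 and all reagents are assumed purchasable.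

Step 1
Reactants: 1 4-(benzyloxy)phenol
Product: 2 4-(benzyloxy)-2-chlorophenol
Conditions: SO2Cl2 (1.0 equiv), cat. i-Bu2NH, toluene, 0 °C to rt
Reagents that add atoms: sulfuryl chloride, O=S(=O)(Cl)Cl
Why: Electrophilic aromatic chlorination; the free hydroxyl is the strongest activator and its para position is blocked, so substitution should go ortho to OH, and one equivalent of reagent on a ring deactivated by the first chlorine should hold it at the mono stage.

Step 2
Reactants: 2 4-(benzyloxy)-2-chlorophenol
Product: 3 4-(benzyloxy)-2-bromo-6-chlorophenol
Conditions: NBS (1.0 equiv), cat. i-Pr2NH, CH2Cl2, 0 °C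
Reagents that add atoms: N-bromosuccinimide, O=C1CCC(=O)N1Br
Why: Amine-catalysed ortho-bromination of a phenol; only one position ortho to the hydroxyl remains, and the positions next to the ether oxygen are less activated and, in one case, flanked by chlorine.

Step 3
Reactants: 3 4-(benzyloxy)-2-bromo-6-chlorophenol
Product: 7 4-(benzyloxy)-2-chloro-6-(trimethylsilyl)phenyl trifluoromethanesulfonate, via aryl silyl ether 4 (not isolated), via aryllithium 5 (not isolated), via lithium silylphenoxide 6 (not isolated)
Conditions: HMDS, THF, reflux, volatiles removed in vacuo; n-BuLi, THF, −100 to −78 °C; Tf2O, −78 °C to rt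
Reagents that add atoms: hexamethyldisilazane, C[Si](C)(C)N[Si](C)(C)C; trifluoromethanesulfonic anhydride, O=S(=O)(OS(=O)(=O)C(F)(F)F)C(F)(F)F
Why: One-pot O-silylation, bromine–lithium exchange, retro-Brook (1,3 oxygen-to-carbon) silyl migration and O-triflation, the standard entry to 2-silylaryl triflates from 2-bromophenols. Exchange at bromine is far faster than at chlorine, and aryllithium 5 is meta to chlorine, so it cannot eliminate LiCl.

Step 4
Reactants: 8 4-ethynyl-1,2-dimethoxybenzene
Product: 10 3-(3,4-dimethoxyphenyl)prop-2-ynoic acid, via lithium acetylide 9 (not isolated)
Conditions: n-BuLi, THF, −78 °C; CO2 (dry gas), −78 °C to rt; aq. HCl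
Reagents that add atoms: carbon dioxide, O=C=O
Why: Deprotonation of a terminal alkyne and carboxylation of the acetylide; the aryl methyl ethers are inert to n-BuLi at −78 °C and acidification releases the free acid.

Step 5
Reactants: 7 4-(benzyloxy)-2-chloro-6-(trimethylsilyl)phenyl trifluoromethanesulfonate; 10 3-(3,4-dimethoxyphenyl)prop-2-ynoic acid
Product: 13 7-(benzyloxy)-5-chloro-3',4'-dimethoxyflavone, via aryne 11 (not isolated), via cesium acylphenoxide 12 (not isolated)
Conditions: CsF (4 equiv), THF, 125 °C, sealed tube; 7 in 1.5-fold excess
Reagents that add atoms: none
Why: Fluoride attacks silicon of 7 and triflate leaves, giving aryne 11 whose strained bond joins the future C4a and C8a. The cesium carboxylate of 10 adds through oxygen to C8a, the aryne carbon remote from chlorine, because the C5 chlorine withdraws inductively, makes C8a the more electrophilic terminus and stabilises the negative charge developing at C4a; this outweighs the small opposite preference of the C7 benzyloxy group, which lies further from the reacting carbons. The ortho-chloroaryl anion then attacks the ester carbonyl through a four-membered transition state and the acyl C–O bond breaks, transferring the acyl group to C4a (net insertion of the aryne into the carboxyl C–O bond) and leaving the 2-acylphenoxide 12. Ring C, the only ring formed, closes by 6-endo-dig oxa-Michael addition of the phenoxide oxygen to the β-carbon of the ynone, and protonation at C3 by the HF equivalent released from the acid gives 13. The closest known reaction type is the fluoride-induced insertion of arynes into the C–O bond of carboxylic acids to give ortho-hydroxyaryl ketones, which with arylpropiolic acids runs on to flavones. No stereocentre is formed. The step needs regioselective addition (secured by chlorine), acyl transfer faster than protonation of the aryl anion (favoured by the aprotic medium and high temperature) and endo rather than 5-exo closure (favoured because the β-carbon is the electrophilic end of the ynone).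

Step 6
Reactants: 13 7-(benzyloxy)-5-chloro-3',4'-dimethoxyflavone
Product: 14 7-hydroxy-3',4'-dimethoxyflavone
Conditions: H2 (1 atm), 10% Pd/C, Et3N (3 equiv), MeOH/THF, rt
Reagents that add atoms: none
Why: Heterogeneous hydrogenolysis cleaves the aryl benzyl ether and hydrodechlorinates the electron-poor aryl chloride peri to the carbonyl, with the amine taking up HCl. The vinylogous-ester C2=C3 bond of a flavone should be reduced much more slowly under these mild conditions.

Step 7
Reactants: 14 7-hydroxy-3',4'-dimethoxyflavone
Product: 15 2-(3,4-dimethoxyphenyl)-7-[(3-methylbut-2-en-1-yl)oxy]-4H-chromen-4-one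
Conditions: prenyl bromide (1.2 equiv), K2CO3, acetone, reflux
Reagents that add atoms: 1-bromo-3-methylbut-2-ene (prenyl bromide), CC(C)=CCBr
Why: Williamson ether synthesis on the only hydroxyl present; the acidic 7-OH is ionised by K2CO3 and SN2 displacement at the primary allylic bromide should give the linear O-prenyl ether.

Step 8
Reactants: 15 2-(3,4-dimethoxyphenyl)-7-[(3-methylbut-2-en-1-yl)oxy]-4H-chromen-4-one
Product: 18 3-hydroxy-2-(3,4-dimethoxyphenyl)-7-[(3-methylbut-2-en-1-yl)oxy]-4H-chromen-4-one (target), via 3-lithioflavone 16 (not isolated), via dimethyl boronate 17 (not isolated)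
Conditions: LiN(i-Pr)2 (1.3 equiv), THF, −78 °C; B(OMe)3, −78 to 0 °C; AcOH then 30% aq. H2O2, 0 °C to rt
Reagents that add atoms: hydrogen peroxide, OO
Why: Lithiation of the flavone C3–H (the only vinylic hydrogen, next to the carbonyl whose oxygen coordinates lithium), borylation and peroxide-induced migration of C3 from boron to oxygen form an established flavone-to-flavonol sequence. Hydrogen peroxide without a strong acid does not epoxidise an isolated trisubstituted alkene, so the prenyl ether should survive.

Compound list

1 | 4-(benzyloxy)phenol | Oc1ccc(OCc2ccccc2)cc1 | starting material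
2 | 4-(benzyloxy)-2-chlorophenol | Oc1ccc(OCc2ccccc2)cc1Cl | intermediate
3 | 4-(benzyloxy)-2-bromo-6-chlorophenol | Oc1c(Br)cc(OCc2ccccc2)cc1Cl | intermediate
4 | [4-(benzyloxy)-2-bromo-6-chlorophenoxy]trimethylsilane | C[Si](C)(C)Oc1c(Br)cc(OCc2ccccc2)cc1Cl | intermediate
5 | {5-(benzyloxy)-3-chloro-2-[(trimethylsilyl)oxy]phenyl}lithium | [Li]c1cc(OCc2ccccc2)cc(Cl)c1O[Si](C)(C)C | intermediate
6 | lithium 4-(benzyloxy)-2-chloro-6-(trimethylsilyl)phenolate | [Li+].[O-]c1c(Cl)cc(OCc2ccccc2)cc1[Si](C)(C)C | intermediate
7 | 4-(benzyloxy)-2-chloro-6-(trimethylsilyl)phenyl trifluoromethanesulfonate | C[Si](C)(C)c1cc(OCc2ccccc2)cc(Cl)c1OS(=O)(=O)C(F)(F)F | intermediate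
8 | 4-ethynyl-1,2-dimethoxybenzene | C#Cc1ccc(OC)c(OC)c1 | starting material
9 | lithium (3,4-dimethoxyphenyl)acetylide | [Li]C#Cc1ccc(OC)c(OC)c1 | intermediate
10 | 3-(3,4-dimethoxyphenyl)prop-2-ynoic acid | COc1ccc(C#CC(=O)O)cc1OC | intermediate
11 | 5-(benzyloxy)-3-chlorobenzyne (5-(benzyloxy)-3-chloro-1,2-didehydrobenzene) | ClC1=CC(OCc2ccccc2)=CC#C1 | intermediate
12 | cesium 5-(benzyloxy)-3-chloro-2-[3-(3,4-dimethoxyphenyl)prop-2-ynoyl]phenolate | [Cs+].[O-]c1cc(OCc2ccccc2)cc(Cl)c1C(=O)C#Cc1ccc(OC)c(OC)c1 | intermediate
13 | 7-(benzyloxy)-5-chloro-3',4'-dimethoxyflavone (7-(benzyloxy)-5-chloro-2-(3,4-dimethoxyphenyl)-4H-chromen-4-one) | COc1ccc(-c2cc(=O)c3c(Cl)cc(OCc4ccccc4)cc3o2)cc1OC | intermediate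
14 | 7-hydroxy-3',4'-dimethoxyflavone (2-(3,4-dimethoxyphenyl)-7-hydroxy-4H-chromen-4-one) | COc1ccc(-c2cc(=O)c3ccc(O)cc3o2)cc1OC | intermediate
15 | 2-(3,4-dimethoxyphenyl)-7-[(3-methylbut-2-en-1-yl)oxy]-4H-chromen-4-one | COc1ccc(-c2cc(=O)c3ccc(OCC=C(C)C)cc3o2)cc1OC | intermediate
16 | {2-(3,4-dimethoxyphenyl)-7-[(3-methylbut-2-en-1-yl)oxy]-4-oxo-4H-chromen-3-yl}lithium | [Li]c1c(-c2ccc(OC)c(OC)c2)oc2cc(OCC=C(C)C)ccc2c1=O | intermediate
17 | dimethyl {2-(3,4-dimethoxyphenyl)-7-[(3-methylbut-2-en-1-yl)oxy]-4-oxo-4H-chromen-3-yl}boronate | COB(OC)c1c(-c2ccc(OC)c(OC)c2)oc2cc(OCC=C(C)C)ccc2c1=O | intermediate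
18 | 3-hydroxy-2-(3,4-dimethoxyphenyl)-7-[(3-methylbut-2-en-1-yl)oxy]-4H-chromen-4-one | COc1ccc(-c2oc3cc(OCC=C(C)C)ccc3c(=O)c2O)cc1OC | target

Total step count: 8. Longest linear sequence: 7 steps (steps 1, 2, 3, 5, 6, 7 and 8, from 1 to 18); step 4 is a one-step branch.

Least certain steps

Step 5 (key step). The most likely failure is protonation of the aryl anion before acyl transfer, which would stop the sequence at simple O-arylation of the acid. The ortho chlorine makes this more likely because it both stabilises that anion and crowds the four-membered transition state. Further risks are partial loss of regiocontrol through the opposing benzyloxy bias, thermal decarboxylation of the propiolate at 125 °C, and 5-exo instead of 6-endo closure. The fallback sets out from 8 and rejoins the route at 15. Purchased 2,4-dihydroxybenzaldehyde F1 is alkylated at its non-chelated 4-hydroxyl (prenyl bromide, K2CO3, acetone, rt) to give 2-hydroxy-4-[(3-methylbut-2-en-1-yl)oxy]benzaldehyde F2. Compound 8 is lithiated with n-BuLi and a little over two equivalents of the resulting acetylide 9 are added to F2 in THF at −78 °C to rt, giving racemic 2-[3-(3,4-dimethoxyphenyl)-1-hydroxyprop-2-yn-1-yl]-5-[(3-methylbut-2-en-1-yl)oxy]phenol F3. MnO2 in CH2Cl2 oxidises the benzylic propargylic carbinol to 3-(3,4-dimethoxyphenyl)-1-{2-hydroxy-4-[(3-methylbut-2-en-1-yl)oxy]phenyl}prop-2-yn-1-one F4. Et2NH in EtOH then closes ring C by conjugate addition of the amine, attack of the phenol and loss of the amine, giving 15. This replaces the aryne by a classical ynone cyclisation, carries the prenyl ether from the start and makes steps 1 to 3, 6 and 7 unnecessary, at the cost of the three-bond key step.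

Step 8. The most likely failure is ring opening of the 3-lithiated chromone by β-elimination of the ring phenoxide if the anion warms before it is borylated. Competing deprotonation at C8 (between two oxygens) or at the allylic O–CH2 (leading to Wittig rearrangement), and attack on the prenyl alkene if peracetic acid builds up during oxidation, are further risks. The fallback sets out from 14 and rejoins at 18; it introduces the C3 oxygen by epoxidation before the prenyl group is present. Acetylation (Ac2O, pyridine) gives 7-acetoxy-3',4'-dimethoxyflavone F5. Dimethyldioxirane in acetone/CH2Cl2 epoxidises the C2=C3 bond to racemic 7-acetoxy-2,3-epoxy-3',4'-dimethoxyflavanone F6, which catalytic p-TsOH isomerises to 7-acetoxy-3-hydroxy-3',4'-dimethoxyflavone F7. Methanolysis (K2CO3, MeOH) gives 3,7-dihydroxy-3',4'-dimethoxyflavone F8. One equivalent each of K2CO3 and prenyl bromide in DMF should then alkylate the more acidic 7-hydroxyl rather than the chelated 3-hydroxyl, giving 18. This fallback is longer and its last alkylation relies on an acidity difference, but it avoids organolithium chemistry on the prenyl ether.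

Step 6. The most likely failure is stalling of the C–Cl hydrogenolysis once the benzyl group is gone, because chloride and amine slow the catalyst; forcing the reaction risks over-reduction of the C2=C3 bond. The fallback sets out from 13 and rejoins at 14; it separates the two cleavages and uses no hydrogen gas. Homogeneous hydrodechlorination (cat. Pd(OAc)2, polymethylhydrosiloxane, aq. KF, THF, rt) gives 7-(benzyloxy)-3',4'-dimethoxyflavone F9. Lewis-acid debenzylation (BCl3, pentamethylbenzene, CH2Cl2, −78 °C) then gives 14 while leaving the methyl ethers and the pyranone alkene intact.

Step 1. The most likely failure is over-chlorination at the second position ortho to the hydroxyl, with some attack next to the ether oxygen, since both oxygens activate the ring. The fallback sets out from 1 and rejoins at 2; it replaces electrophilic substitution by directed metalation. Carbamoylation (ClCONEt2, K2CO3, MeCN, reflux) gives 4-(benzyloxy)phenyl diethylcarbamate F10. Directed ortho-lithiation (s-BuLi, TMEDA, THF, −78 °C) next to the carbamate, the stronger directing group, followed by quenching with C2Cl6, gives 4-(benzyloxy)-2-chlorophenyl diethylcarbamate F11. Hydrolysis (NaOH, EtOH, reflux) returns 2 with exactly one chlorine.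

## Further compounds

F1 | step 5 | 2,4-dihydroxybenzaldehyde (purchased) | O=Cc1ccc(O)cc1O
F2 | step 5 | 2-hydroxy-4-[(3-methylbut-2-en-1-yl)oxy]benzaldehyde | CC(C)=CCOc1ccc(C=O)c(O)c1
F3 | step 5 | 2-[3-(3,4-dimethoxyphenyl)-1-hydroxyprop-2-yn-1-yl]-5-[(3-methylbut-2-en-1-yl)oxy]phenol (racemic) | COc1ccc(C#CC(O)c2ccc(OCC=C(C)C)cc2O)cc1OC
F4 | step 5 | 3-(3,4-dimethoxyphenyl)-1-{2-hydroxy-4-[(3-methylbut-2-en-1-yl)oxy]phenyl}prop-2-yn-1-one | COc1ccc(C#CC(=O)c2ccc(OCC=C(C)C)cc2O)cc1OC
F5 | step 8 | 7-acetoxy-3',4'-dimethoxyflavone | COc1ccc(-c2cc(=O)c3ccc(OC(C)=O)cc3o2)cc1OC
F6 | step 8 | 7-acetoxy-2,3-epoxy-3',4'-dimethoxyflavanone (racemic) | COc1ccc(C23OC2C(=O)c2ccc(OC(C)=O)cc2O3)cc1OC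
F7 | step 8 | 7-acetoxy-3-hydroxy-3',4'-dimethoxyflavone | COc1ccc(-c2oc3cc(OC(C)=O)ccc3c(=O)c2O)cc1OC
F8 | step 8 | 3,7-dihydroxy-3',4'-dimethoxyflavone | COc1ccc(-c2oc3cc(O)ccc3c(=O)c2O)cc1OC
F9 | step 6 | 7-(benzyloxy)-3',4'-dimethoxyflavone | COc1ccc(-c2cc(=O)c3ccc(OCc4ccccc4)cc3o2)cc1OC
F10 | step 1 | 4-(benzyloxy)phenyl diethylcarbamate | CCN(CC)C(=O)Oc1ccc(OCc2ccccc2)cc1
F11 | step 1 | 4-(benzyloxy)-2-chlorophenyl diethylcarbamate | CCN(CC)C(=O)Oc1ccc(OCc2ccccc2)cc1Cl
A1 | alternative 1 | 2-(4,5-dimethoxycyclohexa-1,4-dien-1-yl)-7-[(3-methylbut-2-en-1-yl)oxy]-4-oxo-4H-chromen-3-yl acetate | COC1=C(OC)CC(c2oc3cc(OCC=C(C)C)ccc3c(=O)c2OC(C)=O)=CC1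
A2 | alternative 1 | 2-ethynyl-7-[(3-methylbut-2-en-1-yl)oxy]-4-oxo-4H-chromen-3-yl acetate | C#Cc1oc2cc(OCC=C(C)C)ccc2c(=O)c1OC(C)=O
A3 | alternative 1 | 2,3-dimethoxybuta-1,3-diene | C=C(OC)C(=C)OC
A4 | alternative 2 | 3,7-dihydroxy-3',4'-dimethoxyflavone | COc1ccc(-c2oc3cc(O)ccc3c(=O)c2O)cc1OC
A5 | alternative 2 | 2-bromo-2-[bromo(3,4-dimethoxyphenyl)methyl]-6-hydroxy-1-benzofuran-3(2H)-one (mixture of racemic diastereomers) | COc1ccc(C(Br)C2(Br)Oc3cc(O)ccc3C2=O)cc1OC
A6 | alternative 2 | (Z)-2-(3,4-dimethoxybenzylidene)-6-hydroxy-1-benzofuran-3(2H)-one | COc1ccc(/C=C2\Oc3cc(O)ccc3C2=O)cc1OC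
A7 | alternative 3 | trans-2-(3,4-dimethoxyphenyl)-3-hydroxy-7-[(3-methylbut-2-en-1-yl)oxy]chroman-4-one (racemic, one enantiomer drawn) | COc1ccc([C@@H]2Oc3cc(OCC=C(C)C)ccc3C(=O)[C@H]2O)cc1OC
A8 | alternative 3 | 2-[1-(3,4-dimethoxyphenyl)-2-oxoethoxy]-4-[(3-methylbut-2-en-1-yl)oxy]benzaldehyde (racemic) | COc1ccc(C(C=O)Oc2cc(OCC=C(C)C)ccc2C=O)cc1OC
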